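## Retrosynthetic overview

1. Target 18 ⇐ ketal hydrolysis of enone acetonide 17 ⇐ β-elimination of the C3 hydroxyl of ketol 15.
2. Key disconnection of 15: the C2–C3 bond (aldol) and the C1–C6 bond (crossed benzoin, the C1 aldehyde carbon umpoled against the C6 ketone carbon) are cut together, giving acetaldehyde 13 (C1–C2) and keto-aldehyde 12 (C3–C6).
3. Enabling feature: the ring holds an α-ketol (C1 carbonyl beside the C6 tertiary carbinol) joined through C2=C3 to the C4 carbinol. C1–C2 is therefore an acetaldehyde unit usable first as C2 enamine donor and then as C1 acyl anion, and C3–C6 with its trans O4/O5 pair is the L-threitol skeleton. The trans-fused dioxolane on O4/O5 is a temporary ring that blocks every five-ring closure.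
4. 12 ⇐ twofold oxidation of diol 11 ⇐ aldehyde 8 (from 2,3-O-isopropylidene-L-threitol 6) + C21 Grignard 9; bromide 5 ⇐ Z-selective Wittig of 2 with ylide 4.
5. Ring order: the dioxolane comes with 6; the cyclohexanone ring is the only ring made, and it is closed in the key step.

Key step: step 8

Remark: ring locants C1–C6 are those of the cyclohex-2-en-1-one name of 18; 1, 3, 6 and 13 are taken as commercial; alkoxide salts and catalyst-bound species are counted as forms of the compound they derive from.

## Route

Step 1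
Reactants: 1 12-bromododecan-1-ol
Product: 2 12-bromododecanal
Conditions: Dess–Martin periodinane, CH2Cl2, 0 °C to rt
Reagents that add atoms: none
Why: Dess–Martin oxidation of a primary alcohol should stop cleanly at the aldehyde and leave the primary bromide untouched, and no stereocentre is formed.

Step 2
Reactants: 2 12-bromododecanal; 3 nonyl(triphenyl)phosphonium bromide
Product: 5 (12Z)-1-bromohenicos-12-ene, via nonylidene(triphenyl)phosphorane 4 (not isolated)
Conditions: 3, NaN(SiMe3)2, THF, −78 °C; then 2, −78 °C to rt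
Reagents that add atoms: none
Why: Wittig olefination with a non-stabilised ylide under lithium-free conditions should close the cis-oxaphosphetane kinetically and so set the Z double bond, the aldehyde reacting far faster than the remote primary bromide.

Step 3
Reactants: 6 [(4S,5S)-2,2-dimethyl-1,3-dioxolane-4,5-diyl]dimethanol (2,3-O-isopropylidene-L-threitol)
Product: 7 [(4S,5S)-5-({[tert-butyl(dimethyl)silyl]oxy}methyl)-2,2-dimethyl-1,3-dioxolan-4-yl]methanol
Conditions: NaH (1.0 equiv), THF, 0 °C; then TBSCl (1.0 equiv), rt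
Reagents that add atoms: tert-butyl(chloro)dimethylsilane (TBSCl), CC(C)(C)[Si](C)(C)Cl
Why: O-silylation through the sparingly soluble monosodium alkoxide of a C2-symmetric diol should stop after one silyl group, and because both hydroxyls are homotopic only one product can form and no stereocentre is touched.

Step 4
Reactants: 7 [(4S,5S)-5-({[tert-butyl(dimethyl)silyl]oxy}methyl)-2,2-dimethyl-1,3-dioxolan-4-yl]methanol
Product: 8 (4R,5S)-5-({[tert-butyl(dimethyl)silyl]oxy}methyl)-2,2-dimethyl-1,3-dioxolane-4-carbaldehyde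
Conditions: Dess–Martin periodinane, pyridine, CH2Cl2, 0 °C to rt
Reagents that add atoms: none
Why: Dess–Martin oxidation under pyridine buffering should give the α-alkoxy aldehyde without epimerisation, the trans-dioxolane being the more stable arrangement in any case.

Step 5
Reactants: 5 (12Z)-1-bromohenicos-12-ene; 8 (4R,5S)-5-({[tert-butyl(dimethyl)silyl]oxy}methyl)-2,2-dimethyl-1,3-dioxolane-4-carbaldehyde
Product: 10 (13Z)-1-[(4S,5S)-5-({[tert-butyl(dimethyl)silyl]oxy}methyl)-2,2-dimethyl-1,3-dioxolan-4-yl]docos-13-en-1-ol (both C1 epimers), via (12Z)-henicos-12-en-1-ylmagnesium bromide 9 (not isolated)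
Conditions: 5, Mg, THF, rt to 40 °C; then 8, −78 to 0 °C; then H2O
Reagents that add atoms: none
Why: Grignard addition to an aldehyde joins the chain to the threitol unit, and the new carbinol centre needs no control because it becomes the C6 ketone in step 7.

Step 6
Reactants: 10 (13Z)-1-[(4S,5S)-5-({[tert-butyl(dimethyl)silyl]oxy}methyl)-2,2-dimethyl-1,3-dioxolan-4-yl]docos-13-en-1-ol
Product: 11 (13Z)-1-[(4S,5S)-5-(hydroxymethyl)-2,2-dimethyl-1,3-dioxolan-4-yl]docos-13-en-1-ol (both C1 epimers)
Conditions: HF·pyridine, pyridine, THF, 0 °C to rt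
Reagents that add atoms: none
Why: Fluoride-driven cleavage of a primary silyl ether under buffered HF·pyridine should leave the acetonide and the Z-alkene intact.

Step 7
Reactants: 11 (13Z)-1-[(4S,5S)-5-(hydroxymethyl)-2,2-dimethyl-1,3-dioxolan-4-yl]docos-13-en-1-ol
Product: 12 (4R,5R)-5-[(13Z)-docos-13-enoyl]-2,2-dimethyl-1,3-dioxolane-4-carbaldehyde
Conditions: Dess–Martin periodinane (2.4 equiv), pyridine, CH2Cl2, 0 °C to rt; used at once
Reagents that add atoms: none
Why: Twofold Dess–Martin oxidation should convert the 1,4-diol directly into the keto-aldehyde under near-neutral conditions, the trans-fused acetonide preventing lactol formation at the half-oxidised stage and holding both α-alkoxy centres in their more stable trans arrangement.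

Step 8
Reactants: 12 (4R,5R)-5-[(13Z)-docos-13-enoyl]-2,2-dimethyl-1,3-dioxolane-4-carbaldehyde; 13 acetaldehyde
Product: 15 (3aR,4R,7aS)-4,7-dihydroxy-4-[(12Z)-henicos-12-en-1-yl]-2,2-dimethyl-3a,6,7,7a-tetrahydro-1,3-benzodioxol-5(4H)-one (both C7 epimers), via β-hydroxy aldehyde 14 (not isolated)
Conditions: (i) 13 (5 equiv), (S)-bis[3,5-bis(trifluoromethyl)phenyl](pyrrolidin-2-yl)methanol (10 mol%), DMF, 4 °C; excess 13 stripped at 0 °C under reduced pressure; (ii) 2-(pentafluorophenyl)-6,7-dihydro-5H-pyrrolo[2,1-c][1,2,4]triazol-2-ium tetrafluoroborate (15 mol%), NaOAc (20 mol%), CHCl3, rt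
Reagents that add atoms: none
Why: Proposed new method: acetaldehyde is used twice in one flask, first as its prolinol enamine (normal reactivity at C2), which adds to the more electrophilic α-alkoxy aldehyde of 12 to form C2–C3 and give aldol 14, and then, once the excess is stripped, as the Breslow intermediate of the new unbranched formyl group (reversed polarity at C1), which adds to the chain-bearing ketone to form C1–C6; the closest known reaction types are the diarylprolinol-catalysed crossed aldol of acetaldehyde with electrophilic aldehydes, the triazolylidene-catalysed intramolecular aldehyde–ketone crossed benzoin to six-membered tertiary α-ketols, and secondary-amine/carbene relay cascades (Michael then benzoin) that show the two catalysts can share a flask. The cyclohexanone ring closes in 6-exo-trig (enolexo) mode. The C3 carbinol centre is formed without control and is erased in step 9, so both epimers converge, whereas C6 is set by the substrate: in the chair-like transition state the trans-fused dioxolane fixes O4 and O5 equatorial, the C5–O bond lies antiperiplanar to the incoming carbon (polar Felkin–Anh arrangement) and the long chain sits equatorial, so the new hydroxyl should end axial and cis to O5. The step needs aldehyde-over-ketone selectivity in the aldol (secured by the reactivity gap and by the α-branched aldehyde of 12 being a poor enamine donor), six- over five-ring closure (a C2-enamine aldol onto the ketone or a hemiketal would give a strained trans-fused bicyclo[3.3.0] system, which the acetonide forbids) and carbene chemistry only after acetaldehyde has left (secured by the order of addition).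

Step 9
Reactants: 15 (3aR,4R,7aS)-4,7-dihydroxy-4-[(12Z)-henicos-12-en-1-yl]-2,2-dimethyl-3a,6,7,7a-tetrahydro-1,3-benzodioxol-5(4H)-one
Product: 17 (3aR,4R,7aS)-4-hydroxy-4-[(12Z)-henicos-12-en-1-yl]-2,2-dimethyl-3a,7a-dihydro-1,3-benzodioxol-5(4H)-one, via C7 mesylate 16 (not isolated)
Conditions: MsCl (1.2 equiv), Et3N (3 equiv), CH2Cl2, −20 to 0 °C
Reagents that add atoms: none
Why: Mesylation of the secondary β-hydroxyl (the tertiary α-ketol hydroxyl being too hindered) followed by E1cB elimination through the C2 enolate should give the conjugated enone, so both C3 epimers converge on one product and the three remaining stereocentres are untouched.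

Step 10
Reactants: 17 (3aR,4R,7aS)-4-hydroxy-4-[(12Z)-henicos-12-en-1-yl]-2,2-dimethyl-3a,7a-dihydro-1,3-benzodioxol-5(4H)-one
Product: 18 (4S,5R,6R)-4,5,6-trihydroxy-6-[(12Z)-henicos-12-en-1-yl]cyclohex-2-en-1-one
Conditions: AcOH–H2O (4:1), 40 °C
Reagents that add atoms: none
Why: Acid-catalysed hydrolysis of the strained trans-fused isopropylidene ketal should release the 4,5-diol without touching any stereocentre, the electron-poor enone disfavouring ionisation at the allylic and tertiary carbinol positions.

## Compound list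

1 | 12-bromododecan-1-ol | OCCCCCCCCCCCCBr | starting material
2 | 12-bromododecanal | O=CCCCCCCCCCCCBr | intermediate
3 | nonyl(triphenyl)phosphonium bromide | CCCCCCCCC[P+](c1ccccc1)(c1ccccc1)c1ccccc1.[Br-] | starting material
4 | nonylidene(triphenyl)phosphorane | CCCCCCCCC=P(c1ccccc1)(c1ccccc1)c1ccccc1 | intermediate
5 | (12Z)-1-bromohenicos-12-ene | BrCCCCCCCCCCC/C=C\CCCCCCCC | intermediate
6 | [(4S,5S)-2,2-dimethyl-1,3-dioxolane-4,5-diyl]dimethanol (2,3-O-isopropylidene-L-threitol) | OC[C@@H]1OC(C)(C)O[C@H]1CO | starting material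
7 | [(4S,5S)-5-({[tert-butyl(dimethyl)silyl]oxy}methyl)-2,2-dimethyl-1,3-dioxolan-4-yl]methanol | CC(C)(C)[Si](C)(C)OC[C@@H]1OC(C)(C)O[C@H]1CO | intermediate
8 | (4R,5S)-5-({[tert-butyl(dimethyl)silyl]oxy}methyl)-2,2-dimethyl-1,3-dioxolane-4-carbaldehyde | CC(C)(C)[Si](C)(C)OC[C@@H]1OC(C)(C)O[C@H]1C=O | intermediate
9 | (12Z)-henicos-12-en-1-ylmagnesium bromide | Br[Mg]CCCCCCCCCCC/C=C\CCCCCCCC | intermediate
10 | (13Z)-1-[(4S,5S)-5-({[tert-butyl(dimethyl)silyl]oxy}methyl)-2,2-dimethyl-1,3-dioxolan-4-yl]docos-13-en-1-ol, both C1 epimers | CC(C)(C)[Si](C)(C)OC[C@@H]1OC(C)(C)O[C@H]1C(O)CCCCCCCCCCC/C=C\CCCCCCCC | intermediate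
11 | (13Z)-1-[(4S,5S)-5-(hydroxymethyl)-2,2-dimethyl-1,3-dioxolan-4-yl]docos-13-en-1-ol, both C1 epimers | OC[C@@H]1OC(C)(C)O[C@H]1C(O)CCCCCCCCCCC/C=C\CCCCCCCC | intermediate
12 | (4R,5R)-5-[(13Z)-docos-13-enoyl]-2,2-dimethyl-1,3-dioxolane-4-carbaldehyde | O=C[C@@H]1OC(C)(C)O[C@H]1C(=O)CCCCCCCCCCC/C=C\CCCCCCCC | intermediate
13 | acetaldehyde | CC=O | starting material
14 | 3-{(4S,5R)-5-[(13Z)-docos-13-enoyl]-2,2-dimethyl-1,3-dioxolan-4-yl}-3-hydroxypropanal, both C3 epimers | O=CCC(O)[C@@H]1OC(C)(C)O[C@H]1C(=O)CCCCCCCCCCC/C=C\CCCCCCCC | intermediate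
15 | (3aR,4R,7aS)-4,7-dihydroxy-4-[(12Z)-henicos-12-en-1-yl]-2,2-dimethyl-3a,6,7,7a-tetrahydro-1,3-benzodioxol-5(4H)-one, both C7 epimers | CCCCCCCC/C=C\CCCCCCCCCCC[C@]1(O)C(=O)CC(O)[C@H](OC(C)(C)O2)[C@H]12 | intermediate
16 | C7 methanesulfonate of 15 (ring stereocentres as in 15) | CCCCCCCC/C=C\CCCCCCCCCCC[C@]1(O)C(=O)CC(OS(C)(=O)=O)[C@H](OC(C)(C)O2)[C@H]12 | intermediate
17 | (3aR,4R,7aS)-4-hydroxy-4-[(12Z)-henicos-12-en-1-yl]-2,2-dimethyl-3a,7a-dihydro-1,3-benzodioxol-5(4H)-one | CCCCCCCC/C=C\CCCCCCCCCCC[C@]1(O)C(=O)C=C[C@H](OC(C)(C)O2)[C@H]12 | intermediate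
18 | (4S,5R,6R)-4,5,6-trihydroxy-6-[(12Z)-henicos-12-en-1-yl]cyclohex-2-en-1-one | CCCCCCCC/C=C\CCCCCCCCCCC[C@]1(O)C(=O)C=C[C@H](O)[C@H]1O | target

## Step count and risks

Total step count: 10.
Longest linear sequence: 8 steps (steps 1, 2, 5, 6, 7, 8, 9, 10, or equally steps 3, 4, 5, 6, 7, 8, 9, 10).

Steps most likely to fail:

1. Step 8 (Proposed new method). Self-condensation of acetaldehyde or dehydration of the aldol to a trans-enal may outrun the carbene stage, and the free β-hydroxyl may erode turnover in the ring closure. The fallback sets out from 12 and returns at 15 using known reaction types only, trading the organocatalytic relay for a stepwise Lewis-acid route in which the labile aldol is carried as a robust silyl ether. (Ethenyloxy)tris(trimethylsilyl)silane F1, made from ClSi(SiMe3)3 and lithium ethenolate (n-BuLi cleavage of THF), is added to 12 under HNTf2 catalysis in CH2Cl2 (Mukaiyama cross-aldol, which should stop after one addition because of the bulky silyl group). This gives the tris(trimethylsilyl)silyl ether of aldol 14 F2, which is isolated. Carbene-catalysed crossed benzoin closure of F2 with the same triazolium salt and Et3N gives the 7-O-tris(trimethylsilyl)silyl ether of 15 F3, and HF·pyridine then frees the C7 hydroxyl to give 15.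

2. Step 10. Acid-promoted loss of water and aromatisation toward an alkylhydroquinone may compete with ketal hydrolysis on the enone. The fallback sets out from 15 and returns at 18 by reversing the end-game. The acetonide is hydrolysed on the saturated ketol 15 (AcOH–H2O, rt), where no conjugated system drives aromatisation, to give (2R,3R,4S)-2,3,4,5-tetrahydroxy-2-[(12Z)-henicos-12-en-1-yl]cyclohexan-1-one F6. The only hydroxyl β to the ketone is then lost by E1cB dehydration under buffered conditions (piperidinium acetate, THF, rt), giving 18 directly.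

3. Step 7. Epimerisation or β-elimination at the two α-alkoxy carbonyl positions may occur while both carbonyls are generated at once. The fallback sets out from 10 and returns at 12, installing the carbonyls one at a time on protected intermediates. Dess–Martin oxidation of 10 gives (13Z)-1-[(4R,5S)-5-({[tert-butyl(dimethyl)silyl]oxy}methyl)-2,2-dimethyl-1,3-dioxolan-4-yl]docos-13-en-1-one F4. HF·pyridine then gives (13Z)-1-[(4R,5S)-5-(hydroxymethyl)-2,2-dimethyl-1,3-dioxolan-4-yl]docos-13-en-1-one F5, and a final Dess–Martin oxidation of the primary alcohol gives 12, generated immediately before step 8.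

## Further compounds

F1 | step 8 | (ethenyloxy)tris(trimethylsilyl)silane | C=CO[Si]([Si](C)(C)C)([Si](C)(C)C)[Si](C)(C)C
F2 | step 8 | tris(trimethylsilyl)silyl ether of aldol 14 (C3 epimers) | O=CCC(O[Si]([Si](C)(C)C)([Si](C)(C)C)[Si](C)(C)C)[C@@H]1OC(C)(C)O[C@H]1C(=O)CCCCCCCCCCC/C=C\CCCCCCCC
F3 | step 8 | 7-O-tris(trimethylsilyl)silyl ether of 15 (C7 epimers) | CCCCCCCC/C=C\CCCCCCCCCCC[C@]1(O)C(=O)CC(O[Si]([Si](C)(C)C)([Si](C)(C)C)[Si](C)(C)C)[C@H](OC(C)(C)O2)[C@H]12
F4 | step 7 | (13Z)-1-[(4R,5S)-5-({[tert-butyl(dimethyl)silyl]oxy}methyl)-2,2-dimethyl-1,3-dioxolan-4-yl]docos-13-en-1-one | CC(C)(C)[Si](C)(C)OC[C@@H]1OC(C)(C)O[C@H]1C(=O)CCCCCCCCCCC/C=C\CCCCCCCC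
F5 | step 7 | (13Z)-1-[(4R,5S)-5-(hydroxymethyl)-2,2-dimethyl-1,3-dioxolan-4-yl]docos-13-en-1-one | OC[C@@H]1OC(C)(C)O[C@H]1C(=O)CCCCCCCCCCC/C=C\CCCCCCCC
F6 | step 10 | (2R,3R,4S)-2,3,4,5-tetrahydroxy-2-[(12Z)-henicos-12-en-1-yl]cyclohexan-1-one (C5 epimers) | CCCCCCCC/C=C\CCCCCCCCCCC[C@]1(O)C(=O)CC(O)[C@H](O)[C@H]1O
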